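**Retrosynthetic overview**
1. The tridepside is cut at its two aryl ester bonds: ring A carbonyl–O4' of ring B, and ring B carbonyl (on C1')–O4'' of ring C. Rings A and C are taken from aromatic starting materials; only ring B is built.
2. The strategy rests on ring B, the central orsellinate (C1' bearing the ester carbonyl, C2'–OH, C3'–H, C4'–O, C5'–H, C6'–CH3). It is a resorcinol whose two oxygens must emerge differentiated: O2' free next to the ester, O4' masked.
3. Ring B is opened to an α-diazo enone (C1', C2', C5', C6', the methyl and the ester) and a silyl ynol ether (C3', C4'). A Wolff shift makes C5'–C6', a ketene–alkyne [2+2] makes C2'–C3' and C4'–C5', and 4π opening/6π closure makes C1'–C2'.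
4. Order: ring B is formed, desilylated, acylated at O4' by the ring A acid chloride, freed from its tert-butyl ester, esterified with the 4-OH of benzyl orsellinate (ring C), and the benzyl groups are removed by hydrogenolysis.

Key step: step 4

Assumption: 2,3,4-trimethoxy-6-methylbenzaldehyde and orsellinic acid are taken as purchasable; the target has no stereocentre, so the only stereochemical element to control is the E geometry of the enoate from 3 to 13 (ring B locants primed, ring C double-primed).

Step 1
Reactants: 1 butane-2,3-dione; 2 tert-butyl (triphenylphosphoranylidene)acetate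
Product: 3 tert-butyl (2E)-3-methyl-4-oxopent-2-enoate
Conditions: 1 (3 equiv), CH2Cl2, 0 °C → rt
Reagents that add atoms: none
Why: Wittig olefination of one carbonyl of the symmetrical diketone by the ester-stabilized ylide; excess diketone should suppress double olefination, and the stabilized ylide should give mainly the E enoate (acetyl and ester trans), the minor Z isomer being removed by chromatography.

Step 2
Reactants: 3 tert-butyl (2E)-3-methyl-4-oxopent-2-enoate
Product: 6 tert-butyl (2E)-5-diazo-3-methyl-4-oxopent-2-enoate, via lithium enolate 4 (not isolated), via trifluoroacetyl diketone 5 (not isolated)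
Conditions: LiN(SiMe3)2, THF, −78 °C; CF3CO2CH2CF3; aq HCl; then MsN3, Et3N, H2O, MeCN, rt
Reagents that add atoms: methanesulfonyl azide, CS(=O)(=O)N=[N+]=[N-]
Why: Detrifluoroacetylative (Regitz-type) diazo transfer: kinetic deprotonation at −78 °C should take the acetyl methyl rather than the vinylogous C3 methyl, Claisen trifluoroacetylation activates that carbon, and diazo transfer with loss of the trifluoroacetyl group should give the α'-diazo enone with the E enoate untouched.

Step 3
Reactants: 7 trimethylsilylacetylene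
Product: 10 triisopropyl{[(trimethylsilyl)ethynyl]oxy}silane, via lithium (trimethylsilyl)acetylide 8 (not isolated), via lithium silylynolate 9 (not isolated)
Conditions: n-BuLi, THF, −78 °C; LiOOt-Bu (from t-BuOOH, LiN(SiMe3)2), −78 → 0 °C; i-Pr3SiOTf, −78 → 0 °C
Reagents that add atoms: tert-butyl hydroperoxide, CC(C)(C)OO; triisopropylsilyl trifluoromethanesulfonate, CC(C)[Si](C(C)C)(C(C)C)OS(=O)(=O)C(F)(F)F
Why: Oxidation of a lithium acetylide by lithium tert-butyl peroxide (attack at the peroxide oxygen, tert-butoxide leaves) gives the ynolate, and the bulky silyl triflate should silylate at oxygen rather than at the carbon that already carries Me3Si.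

Step 4
Reactants: 6 tert-butyl (2E)-5-diazo-3-methyl-4-oxopent-2-enoate; 10 triisopropyl{[(trimethylsilyl)ethynyl]oxy}silane
Product: 15 tert-butyl 2-hydroxy-6-methyl-4-(triisopropylsilyloxy)-3-(trimethylsilyl)benzoate, via vinylketene 11 (not isolated), via vinylcyclobutenone 12 (not isolated), via dienylketene 13 (not isolated), via cyclohexadienone 14 (not isolated)
Conditions: hν (254 nm, low-pressure Hg lamp, quartz), 10 (1.5 equiv), degassed ClCH2CH2Cl, rt; then 80 °C
Reagents that add atoms: none
Why: Irradiation expels N2 from 6 and the alkenyl group migrates with retention of its E geometry (photochemical Wolff rearrangement, forming C5'–C6') to give vinylketene 11, which the electron-rich ynol silyl ether 10 captures in a ketene–alkyne [2+2] cycloaddition (C2'–C3' and C4'–C5') to give cyclobutenone 12. On warming, 12 opens reversibly by 4π conrotatory cleavage to dienylketene 13, and ring B then closes by 6π disrotatory electrocyclization of the ketene carbon C2' onto the ester-bearing alkene carbon C1'; the doubly activated C1'–H of dienone 14 tautomerizes to phenol 15. The closest known reaction type is the Danheiser benzannulation in its α-diazo ketone variant with siloxyalkynes, applied here to a vinylketene that carries a conjugated ester. No stereocentre survives: the sp3 centres of 12 and 14 form as racemates and are erased by ring opening and aromatization. The step needs [2+2] regioselectivity, secured by the polarization of 10 (the carbon β to oxygen is nucleophilic and bonds to the ketene carbonyl carbon, the developing positive charge being stabilized by oxygen and by the adjacent C–Si bond), so that the ketene oxygen becomes the free O2' and the alkyne oxygen the silylated O4'. It also needs the E enoate geometry set in step 1, which places the ester on the outside of the triene for the 6π closure and keeps its carbonyl oxygen away from the ketene carbon.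

Step 5
Reactants: 15 tert-butyl 2-hydroxy-6-methyl-4-(triisopropylsilyloxy)-3-(trimethylsilyl)benzoate
Product: 17 tert-butyl 2,4-dihydroxy-6-methylbenzoate, via C-silyl resorcinol 16 (not isolated)
Conditions: n-Bu4NF·3H2O (3 equiv), THF, 0 °C → rt; aq NH4Cl
Reagents that add atoms: none
Why: Fluoride desilylation: the aryl Si–O bond is cleaved first, the resulting 2-silylresorcinolate should be protonated by the water present at C3' (the carbon between the two oxygens), and the α-silyl ketone tautomer then loses Me3Si to fluoride (protodesilylation), the tert-butyl ester being inert.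

Step 6
Reactants: 18 2,3,4-trimethoxy-6-methylbenzaldehyde
Product: 19 2,3,4-trihydroxy-6-methylbenzaldehyde
Conditions: BBr3 (4 equiv), CH2Cl2, −78 °C → rt; H2O
Reagents that add atoms: none
Why: Exhaustive Lewis acid cleavage of the three aryl methyl ethers (BBr3 demethylation); the aldehyde is returned when the borate is hydrolysed.

Step 7
Reactants: 19 2,3,4-trihydroxy-6-methylbenzaldehyde
Product: 20 3,4-bis(benzyloxy)-2-hydroxy-6-methylbenzaldehyde
Conditions: BnBr (2.1 equiv), K2CO3 (2.2 equiv), DMF, Ar, rt
Reagents that add atoms: benzyl bromide, BrCc1ccccc1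
Why: Williamson etherification; the 2-OH is held in a hydrogen-bonded chelate with the aldehyde carbonyl and its anion is the least nucleophilic, so two equivalents of benzyl bromide should take O4 and then O3.

Step 8
Reactants: 20 3,4-bis(benzyloxy)-2-hydroxy-6-methylbenzaldehyde
Product: 21 3,4-bis(benzyloxy)-2-methoxy-6-methylbenzaldehyde
Conditions: MeI (excess), K2CO3, DMF, 50 °C
Reagents that add atoms: iodomethane, CI
Why: Williamson methylation of the remaining chelated phenol, which should yield under more forcing conditions (warm polar aprotic solvent, excess small electrophile).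

Step 9
Reactants: 21 3,4-bis(benzyloxy)-2-methoxy-6-methylbenzaldehyde
Product: 22 3,4-bis(benzyloxy)-2-methoxy-6-methylbenzoic acid
Conditions: NaClO2, NaH2PO4, 2-methylbut-2-ene, t-BuOH/H2O, rt
Reagents that add atoms: sodium chlorite, [Na+].[O-]Cl=O
Why: Pinnick oxidation takes the hindered aldehyde to the acid, and the alkene scavenges HOCl so that the electron-rich ring and the benzyl ethers should not be chlorinated.

Step 10
Reactants: 22 3,4-bis(benzyloxy)-2-methoxy-6-methylbenzoic acid; 17 tert-butyl 2,4-dihydroxy-6-methylbenzoate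
Product: 24 tert-butyl 4-{[3,4-bis(benzyloxy)-2-methoxy-6-methylbenzoyl]oxy}-2-hydroxy-6-methylbenzoate, via acid chloride 23 (not isolated)
Conditions: (COCl)2, cat. DMF, CH2Cl2, 0 °C → rt, evaporate; then 17, Et3N, cat. DMAP, CH2Cl2, 0 °C → rt
Reagents that add atoms: none
Why: Acid chloride formation followed by DMAP-catalysed acylation of a phenol; of the two hydroxyls of 17 only the 4'-OH is free, the 2'-OH being chelated to the ester carbonyl, so monoacylation at O4' is expected.

Step 11
Reactants: 24 tert-butyl 4-{[3,4-bis(benzyloxy)-2-methoxy-6-methylbenzoyl]oxy}-2-hydroxy-6-methylbenzoate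
Product: 25 4-{[3,4-bis(benzyloxy)-2-methoxy-6-methylbenzoyl]oxy}-2-hydroxy-6-methylbenzoic acid
Conditions: CF3CO2H/CH2Cl2 (1:4), 0 °C → rt
Reagents that add atoms: none
Why: Acidolysis of the tert-butyl ester with loss of isobutene; the benzyl ethers, the aryl ester and the methyl ether should tolerate brief exposure to dilute acid at or below rt.

Step 12
Reactants: 26 orsellinic acid (2,4-dihydroxy-6-methylbenzoic acid)
Product: 27 benzyl 2,4-dihydroxy-6-methylbenzoate
Conditions: BnBr (1.05 equiv), KHCO3, DMF, rt
Reagents that add atoms: benzyl bromide, BrCc1ccccc1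
Why: Carboxylate O-alkylation: hydrogencarbonate deprotonates only the carboxylic acid, so benzyl bromide should give the benzyl ester and leave both phenols free.

Step 13
Reactants: 25 4-{[3,4-bis(benzyloxy)-2-methoxy-6-methylbenzoyl]oxy}-2-hydroxy-6-methylbenzoic acid; 27 benzyl 2,4-dihydroxy-6-methylbenzoate
Product: 28 benzyl 4-[(4-{[3,4-bis(benzyloxy)-2-methoxy-6-methylbenzoyl]oxy}-2-hydroxy-6-methylbenzoyl)oxy]-2-hydroxy-6-methylbenzoate
Conditions: DCC, cat. DMAP, 27 (1.2 equiv), CH2Cl2, 0 °C → rt
Reagents that add atoms: none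
Why: Steglich esterification; the unchelated 4-OH of 27 is the only nucleophilic phenol present, because the 2-OH of 27 and the 2'-OH of 25 are both hydrogen-bonded to ortho carbonyl groups and flanked.

Step 14
Reactants: 28 benzyl 4-[(4-{[3,4-bis(benzyloxy)-2-methoxy-6-methylbenzoyl]oxy}-2-hydroxy-6-methylbenzoyl)oxy]-2-hydroxy-6-methylbenzoate
Product: 29 4-({4-[(3,4-dihydroxy-2-methoxy-6-methylbenzoyl)oxy]-2-hydroxy-6-methylbenzoyl}oxy)-2-hydroxy-6-methylbenzoic acid (target)
Conditions: H2 (1 atm), 10% Pd/C, EtOAc, rt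
Reagents that add atoms: none
Why: Catalytic hydrogenolysis should remove the two benzyl ethers and the benzyl ester in one operation under neutral conditions that leave both depside esters intact.

**Compound list**
1 | butane-2,3-dione | CC(=O)C(C)=O | starting material
2 | tert-butyl (triphenylphosphoranylidene)acetate | CC(C)(C)OC(=O)C=P(c1ccccc1)(c1ccccc1)c1ccccc1 | starting material
3 | tert-butyl (2E)-3-methyl-4-oxopent-2-enoate | CC(=O)/C(C)=C/C(=O)OC(C)(C)C | intermediate
4 | lithium (3E)-5-tert-butoxy-3-methyl-5-oxopenta-1,3-dien-2-olate (kinetic enolate of 3) | [Li]OC(=C)/C(C)=C/C(=O)OC(C)(C)C | intermediate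
5 | tert-butyl (2E)-7,7,7-trifluoro-3-methyl-4,6-dioxohept-2-enoate | O=C(CC(=O)C(F)(F)F)/C(C)=C/C(=O)OC(C)(C)C | intermediate
6 | tert-butyl (2E)-5-diazo-3-methyl-4-oxopent-2-enoate | [N-]=[N+]=CC(=O)/C(C)=C/C(=O)OC(C)(C)C | intermediate
7 | trimethylsilylacetylene | C#C[Si](C)(C)C | starting material
8 | lithium (trimethylsilyl)acetylide | [Li]C#C[Si](C)(C)C | intermediate
9 | lithium 2-(trimethylsilyl)ethynolate | [Li]OC#C[Si](C)(C)C | intermediate
10 | triisopropyl{[(trimethylsilyl)ethynyl]oxy}silane | C[Si](C)(C)C#CO[Si](C(C)C)(C(C)C)C(C)C | intermediate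
11 | tert-butyl (2E)-3-methyl-5-oxopenta-2,4-dienoate (vinylketene) | O=C=C/C(C)=C/C(=O)OC(C)(C)C | intermediate
12 | tert-butyl (2E)-3-[4-oxo-2-(triisopropylsilyloxy)-3-(trimethylsilyl)cyclobut-2-en-1-yl]but-2-enoate (racemic at the ring CH) | CC(C)[Si](C(C)C)(C(C)C)OC1=C([Si](C)(C)C)C(=O)C1/C(C)=C/C(=O)OC(C)(C)C | intermediate
13 | tert-butyl (2E,4E)-3-methyl-7-oxo-5-(triisopropylsilyloxy)-6-(trimethylsilyl)hepta-2,4,6-trienoate (dienylketene) | O=C=C([Si](C)(C)C)/C(O[Si](C(C)C)(C(C)C)C(C)C)=C\C(C)=C\C(=O)OC(C)(C)C | intermediate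
14 | tert-butyl 6-methyl-2-oxo-4-(triisopropylsilyloxy)-3-(trimethylsilyl)cyclohexa-3,5-diene-1-carboxylate (racemic) | CC1=CC(O[Si](C(C)C)(C(C)C)C(C)C)=C([Si](C)(C)C)C(=O)C1C(=O)OC(C)(C)C | intermediate
15 | tert-butyl 2-hydroxy-6-methyl-4-(triisopropylsilyloxy)-3-(trimethylsilyl)benzoate | Cc1cc(O[Si](C(C)C)(C(C)C)C(C)C)c([Si](C)(C)C)c(O)c1C(=O)OC(C)(C)C | intermediate
16 | tert-butyl 2,4-dihydroxy-6-methyl-3-(trimethylsilyl)benzoate | Cc1cc(O)c([Si](C)(C)C)c(O)c1C(=O)OC(C)(C)C | intermediate
17 | tert-butyl 2,4-dihydroxy-6-methylbenzoate | Cc1cc(O)cc(O)c1C(=O)OC(C)(C)C | intermediate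
18 | 2,3,4-trimethoxy-6-methylbenzaldehyde | COc1cc(C)c(C=O)c(OC)c1OC | starting material
19 | 2,3,4-trihydroxy-6-methylbenzaldehyde | Cc1cc(O)c(O)c(O)c1C=O | intermediate
20 | 3,4-bis(benzyloxy)-2-hydroxy-6-methylbenzaldehyde | Cc1cc(OCc2ccccc2)c(OCc2ccccc2)c(O)c1C=O | intermediate
21 | 3,4-bis(benzyloxy)-2-methoxy-6-methylbenzaldehyde | Cc1cc(OCc2ccccc2)c(OCc2ccccc2)c(OC)c1C=O | intermediate
22 | 3,4-bis(benzyloxy)-2-methoxy-6-methylbenzoic acid | COc1c(C(=O)O)c(C)cc(OCc2ccccc2)c1OCc1ccccc1 | intermediate
23 | 3,4-bis(benzyloxy)-2-methoxy-6-methylbenzoyl chloride | COc1c(C(=O)Cl)c(C)cc(OCc2ccccc2)c1OCc1ccccc1 | intermediate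
24 | tert-butyl 4-{[3,4-bis(benzyloxy)-2-methoxy-6-methylbenzoyl]oxy}-2-hydroxy-6-methylbenzoate | COc1c(C(=O)Oc2cc(C)c(C(=O)OC(C)(C)C)c(O)c2)c(C)cc(OCc2ccccc2)c1OCc1ccccc1 | intermediate
25 | 4-{[3,4-bis(benzyloxy)-2-methoxy-6-methylbenzoyl]oxy}-2-hydroxy-6-methylbenzoic acid | COc1c(C(=O)Oc2cc(C)c(C(=O)O)c(O)c2)c(C)cc(OCc2ccccc2)c1OCc1ccccc1 | intermediate
26 | orsellinic acid (2,4-dihydroxy-6-methylbenzoic acid) | Cc1cc(O)cc(O)c1C(=O)O | starting material
27 | benzyl 2,4-dihydroxy-6-methylbenzoate | Cc1cc(O)cc(O)c1C(=O)OCc1ccccc1 | intermediate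
28 | benzyl 4-[(4-{[3,4-bis(benzyloxy)-2-methoxy-6-methylbenzoyl]oxy}-2-hydroxy-6-methylbenzoyl)oxy]-2-hydroxy-6-methylbenzoate | COc1c(C(=O)Oc2cc(C)c(C(=O)Oc3cc(C)c(C(=O)OCc4ccccc4)c(O)c3)c(O)c2)c(C)cc(OCc2ccccc2)c1OCc1ccccc1 | intermediate
29 | 4-({4-[(3,4-dihydroxy-2-methoxy-6-methylbenzoyl)oxy]-2-hydroxy-6-methylbenzoyl}oxy)-2-hydroxy-6-methylbenzoic acid | COc1c(O)c(O)cc(C)c1C(=O)Oc1cc(C)c(C(=O)Oc2cc(C)c(C(=O)O)c(O)c2)c(O)c1 | target

**Step count and risk**
Total step count: 14.
Longest linear sequence: 8 steps (1, 2, 4, 5, 10, 11, 13, 14; the ring A branch 6, 7, 8, 9, 10, 11, 13, 14 is equally long).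

Steps most likely to fail:

Step 4 (key step). Under 254 nm light the enoate double bond of 6 or 11 may isomerize to Z, after which the ketene would be intercepted by the cis ester carbonyl oxygen (oxa-6π closure to a pyranone). Ketene self-reaction may also outrun the bimolecular [2+2], or the 6π closure onto the ester-bearing terminus may be too slow at 80 °C to compete with decay of 12. The fallback sets out from 26 and comes back at 17. Ring B is taken from the aromatic pool instead of being built: orsellinic acid 26 is treated with O-tert-butyl-N,N'-diisopropylisourea in CH2Cl2 at rt, which should transfer a tert-butyl group to the carboxylic acid only and give 17 directly. Steps 10 to 14 then follow unchanged. This fallback makes no compound outside the list (F0).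

Step 2. The amide base may deprotonate the vinylogous C3 methyl or add to the doubly activated alkene instead of forming the acetyl enolate cleanly, so that trifluoroacetylation and diazo transfer occur at the wrong carbon or not at all. The fallback sets out from 3 and comes back at 6 and avoids enolate chemistry. Condensation of 3 with Me2NCH(OMe)2 (toluene, 80 °C) at the acetyl methyl should give the enaminone tert-butyl (2E,5E)-6-(dimethylamino)-3-methyl-4-oxohexa-2,5-dienoate F1. MsN3 in MeCN at rt then adds across the enamine double bond, and the triazoline fragments to 6 and an N-sulfonylformamidine (diazo transfer to an enaminone).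

Step 13. The activated, doubly ortho-substituted salicylic acid may rearrange to the N-acylurea or acylate its own 2'-hydroxyl (oligomer formation) faster than it is captured by 27. The fallback sets out from 24 and comes back at 29; it uses the fully protected acid as its acid chloride.
- 24 is benzylated at the chelated 2'-OH (BnBr, K2CO3, DMF, 40 °C) to tert-butyl 2-(benzyloxy)-4-{[3,4-bis(benzyloxy)-2-methoxy-6-methylbenzoyl]oxy}-6-methylbenzoate F2.
- CF3CO2H/CH2Cl2 cleaves the tert-butyl ester to 2-(benzyloxy)-4-{[3,4-bis(benzyloxy)-2-methoxy-6-methylbenzoyl]oxy}-6-methylbenzoic acid F3.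
- (COCl)2/cat. DMF converts it into 2-(benzyloxy)-4-{[3,4-bis(benzyloxy)-2-methoxy-6-methylbenzoyl]oxy}-6-methylbenzoyl chloride F4, used without isolation.
- F4 acylates the 4-OH of 27 (Et3N, cat. DMAP, CH2Cl2) to benzyl 4-[(2-(benzyloxy)-4-{[3,4-bis(benzyloxy)-2-methoxy-6-methylbenzoyl]oxy}-6-methylbenzoyl)oxy]-2-hydroxy-6-methylbenzoate F5.
- Hydrogenolysis (H2, 10% Pd/C, EtOAc) of the four benzyl groups then gives 29.

**Further compounds**
F0 | step 4 | none | none
F1 | step 2 | tert-butyl (2E,5E)-6-(dimethylamino)-3-methyl-4-oxohexa-2,5-dienoate | CN(C)/C=C/C(=O)/C(C)=C/C(=O)OC(C)(C)C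
F2 | step 13 | tert-butyl 2-(benzyloxy)-4-{[3,4-bis(benzyloxy)-2-methoxy-6-methylbenzoyl]oxy}-6-methylbenzoate | COc1c(C(=O)Oc2cc(C)c(C(=O)OC(C)(C)C)c(OCc3ccccc3)c2)c(C)cc(OCc2ccccc2)c1OCc1ccccc1
F3 | step 13 | 2-(benzyloxy)-4-{[3,4-bis(benzyloxy)-2-methoxy-6-methylbenzoyl]oxy}-6-methylbenzoic acid | COc1c(C(=O)Oc2cc(C)c(C(=O)O)c(OCc3ccccc3)c2)c(C)cc(OCc2ccccc2)c1OCc1ccccc1
F4 | step 13 | 2-(benzyloxy)-4-{[3,4-bis(benzyloxy)-2-methoxy-6-methylbenzoyl]oxy}-6-methylbenzoyl chloride | COc1c(C(=O)Oc2cc(C)c(C(=O)Cl)c(OCc3ccccc3)c2)c(C)cc(OCc2ccccc2)c1OCc1ccccc1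
F5 | step 13 | benzyl 4-[(2-(benzyloxy)-4-{[3,4-bis(benzyloxy)-2-methoxy-6-methylbenzoyl]oxy}-6-methylbenzoyl)oxy]-2-hydroxy-6-methylbenzoate | COc1c(C(=O)Oc2cc(C)c(C(=O)Oc3cc(C)c(C(=O)OCc4ccccc4)c(O)c3)c(OCc3ccccc3)c2)c(C)cc(OCc2ccccc2)c1OCc1ccccc1
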